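The route rests on cutting ring B (C5–C10, eremophilane numbering) on both sides of its cis-diol carbons: C8–C9 arrive as one two-carbon, glyoxal-level linchpin that is welded to the allylic carbon C7 and to the ring-fusion carbon C10 in a single flask. The precursor is a ring A silyl dienol ether, in which C10 is the γ-terminus of the masked C3 enone, carrying on quaternary C5 a (Z)-allylboronate chain. Allylboration of the linchpin aldehyde forms C7–C8 together with the isopropenyl group and the 7,8-cis relationship; ionising the linchpin's acetal then lets C10 close C9–C10, setting four contiguous stereocentres and the cis ring fusion.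

Key step: step 9

Numbering used: eremophilane numbering (ring A: C1–C5 and C10; ring B: C5–C10; C11–C13 isopropenyl on C7; C14 on C5; C15 on C4). β denotes the face of the C5 methyl group; absolute configurations are those of the SMILES.

Remark on the chemistry: C4 stays epimerisable until step 10. Compounds 13–20 are drawn as the cis-4,5-dimethyl epimers; a C4 epimer formed in step 5 should follow the same course and is converged in step 10.

Step 1
Reactants: 1 3,3-diethoxyprop-1-ene (acrolein diethyl acetal)
Product: 2 3,3-bis(benzyloxy)prop-1-ene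
Conditions: BnOH (2.5 equiv), PPTS (cat.), toluene, 70 °C, reduced pressure (EtOH distilled off)
Reagents that add atoms: benzyl alcohol, OCc1ccccc1
Why: Acid-catalysed transacetalisation is driven to the dibenzyl acetal by removal of ethanol; no stereocentre is formed.

Step 2
Reactants: 2 3,3-bis(benzyloxy)prop-1-ene
Product: 3 2,2-bis(benzyloxy)acetaldehyde
Conditions: O3, CH2Cl2, −78 °C; then Me2S
Reagents that add atoms: ozone, [O-][O+]=O
Why: Ozonolysis with reductive work-up cleaves the terminal alkene to the α,α-dialkoxy aldehyde, the benzyl ethers being inert at −78 °C when ozone is not used in excess.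

Step 3
Reactants: 4 (R)-pent-4-yn-2-ol; 5 angelic acid [(Z)-2-methylbut-2-enoic acid]
Product: 7 (R)-pent-4-yn-2-yl (Z)-2-methylbut-2-enoate, via mixed anhydride 6 (not isolated)
Conditions: 5, 2,4,6-trichlorobenzoyl chloride, Et3N, toluene, rt; then 4, 80 °C
Reagents that add atoms: none
Why: Yamaguchi esterification through the mixed anhydride acylates the secondary alcohol with retention at the carbinol carbon and, run without DMAP, should preserve the (Z)-angelate geometry.

Step 4
Reactants: 7 (R)-pent-4-yn-2-yl (Z)-2-methylbut-2-enoate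
Product: 8 (R)-5-[(Z)-2-methylbut-2-enoyloxy]hex-2-ynoic acid
Conditions: silver iodide AgI (2 mol%), Cs2CO3, CO2 (1 atm), DMF, 50 °C; then aq. HCl
Reagents that add atoms: carbon dioxide, O=C=O
Why: Silver-catalysed C–H carboxylation of the terminal alkyne under carbonate base is mild enough to leave the angelate ester and its geometry intact.

Step 5
Reactants: 9 2-methylbut-1-en-3-yne; 10 3-methylcyclohex-2-en-1-one
Product: 13 (2R,3R)-2,3-dimethyl-3-[(E)-3-methylbuta-1,3-dienyl]cyclohexanone, via dienylalane 11 (not isolated), via aluminium enolate 12 (not isolated)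
Conditions: 9, i-Bu2AlH, hexane, 50 °C; then 10, copper thiophene-2-carboxylate C5H3CuO2S (5 mol%), chiral phosphinamine ligand Ph2P–N[CH(CH3)Ph]2 (10 mol%, enantiomer chosen to give the R quaternary centre), Et2O, −30 °C; then MeLi, THF; MeI, HMPA, −30 to 0 °C
Reagents that add atoms: iodomethane, IC
Why: syn-Hydroalumination gives the (E)-dienylalane, copper-catalysed asymmetric conjugate addition sets the quaternary C5 under ligand control, and the regiospecific aluminium enolate, activated as its ate complex, is methylated at C4, expected mainly anti to the dienyl group (cis-dimethyl).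

Step 6
Reactants: 13 (2R,3R)-2,3-dimethyl-3-[(E)-3-methylbuta-1,3-dienyl]cyclohexanone
Product: 15 (5R,6R)-5,6-dimethyl-5-[(E)-3-methylbuta-1,3-dienyl]cyclohex-2-en-1-one, via trimethylsilyl enol ether 14 (not isolated)
Conditions: LiN(i-Pr)2, THF, −78 °C; Me3SiCl; then Pd(OAc)2 (1.05 equiv), MeCN, rt
Reagents that add atoms: none
Why: Saegusa–Ito oxidation of the kinetic silyl enol ether can only give the C1=C2 enone, because C4–H is tertiary and the other β-position (C5) is quaternary; C4 and C5 are untouched.

Step 7
Reactants: 15 (5R,6R)-5,6-dimethyl-5-[(E)-3-methylbuta-1,3-dienyl]cyclohex-2-en-1-one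
Product: 16 (5R,6R)-1-(tert-butyldimethylsilyloxy)-5,6-dimethyl-5-[(E)-3-methylbuta-1,3-dienyl]cyclohexa-1,3-diene
Conditions: TBSOTf, Et3N, CH2Cl2, 0 °C
Reagents that add atoms: tert-butyldimethylsilyl triflate, CC(C)(C)[Si](C)(C)OS(=O)(=O)C(F)(F)F
Why: Soft enolisation removes a γ-proton at C10 (the α′-proton at C4 is tertiary and flanked by quaternary C5), giving the linear conjugated silyl dienol ether in which C10 is the nucleophilic terminus.

Step 8
Reactants: 16 (5R,6R)-1-(tert-butyldimethylsilyloxy)-5,6-dimethyl-5-[(E)-3-methylbuta-1,3-dienyl]cyclohexa-1,3-diene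
Product: 17 pinacol (Z)-allylboronate: 2-[(2Z)-4-{(1S,6R)-5-(tert-butyldimethylsilyloxy)-1,6-dimethylcyclohexa-2,4-dien-1-yl}-2-methylbut-2-en-1-yl]-4,4,5,5-tetramethyl-1,3,2-dioxaborolane
Conditions: Ni(cod)2 (2.5 mol%), PCy3 (2.5 mol%), pinacolborane, toluene, rt
Reagents that add atoms: pinacolborane, CC1(C)OBOC1(C)C
Why: Nickel-catalysed 1,4-hydroboration of the terminal 1,3-diene delivers H to C6 and boron to C12 through an η3-allylnickel species formed from the s-cis diene, which fixes the (Z)-geometry; the acyclic terminal diene should react faster than the cyclic trisubstituted siloxydiene.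

Step 9
Reactants: 17 pinacol (Z)-allylboronate of the ring A silyl dienol ether; 3 2,2-bis(benzyloxy)acetaldehyde
Product: 20 9β-(benzyloxy)-8β-hydroxy-10βH-eremophila-1,11-dien-3-one, via homoallylic borate 18 (not isolated), via O-boryl enone 19 (not isolated)
Conditions: 3 (1.0 equiv), (S)-TRIP [(S)-3,3′-bis(2,4,6-triisopropylphenyl)-1,1′-binaphthyl-2,2′-diyl hydrogen phosphate] (5 mol%), 4 Å MS, toluene, −30 °C; then CH2Cl2, TMSOTf (1.3 equiv), −78 °C; aq. NaHCO3
Reagents that add atoms: none
Why: The phosphoric acid organises boronate 17 and the aldehyde of 3 in a closed chair (Zimmerman–Traxler) transition state in which the allyl unit is transferred from boron with allylic transposition, C7 bonding to C8 and C11=C12 emerging as the isopropenyl group (borate 18); TMSOTf then ionises the dibenzyl acetal to an O-benzyl oxocarbenium ion at C9, which is captured by C10, the γ-terminus of the silyl dienol ether, and loss of the silyl group restores the ring A enone (19, hydrolysed to 20 on work-up). The closest known reaction types are the chiral-phosphoric-acid-catalysed allylboration of aldehydes with γ-substituted allyl pinacol boronates and the Lewis-acid-mediated vinylogous Mukaiyama addition of 1-siloxy-1,3-dienes to acetals. Ring B is closed in the second event by a 6-exo-trig attack of C10 on the oxocarbenium carbon through a chair transition state. C7 and C8: the (Z)-boronate places C6 axial and the acetal-bearing substituent equatorial, which gives the 7,8-syn (cis) pair, and its absolute sense relative to C5 is imposed by the catalyst, whose enantiomer is chosen by analogy with the usual facial preference of this catalyst class. C9 and C10: with the isopropenyl group and the C5 methyl equatorial, the O-benzyl group takes the equatorial site (the axial one lies under ring A) and C10 can only be reached on the face cis to the C6 arm, so the 9β-ether and the cis ring fusion should result, a trans fusion requiring the isopropenyl group syn-axial to the C5 methyl. The step needs the allylboration to precede any reaction of the dienol ether and γ- rather than α-attack: the siloxydiene should not add to the unactivated aldehyde, TMSOTf is introduced only after the boronate is consumed, and attack through C2 would have to form an eight-membered ring.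

Step 10
Reactants: 20 9β-(benzyloxy)-8β-hydroxy-10βH-eremophila-1,11-dien-3-one
Product: 21 9β-(benzyloxy)-8β-hydroxy-10βH-eremophil-11-en-3-one
Conditions: [(Ph3P)CuH]6 (0.4 equiv), THF, H2O (2 equiv), rt; then NaOMe (0.3 equiv), MeOH, rt
Reagents that add atoms: none
Why: Conjugate reduction by the copper hydride (Stryker reduction) is selective for the enone over the isolated 1,1-disubstituted alkene, and the methoxide stage equilibrates C4 to the equatorial 4β-methyl epimer, since a 4α-methyl group would be syn-axial to the C10–C9 bond.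

Step 11
Reactants: 21 9β-(benzyloxy)-8β-hydroxy-10βH-eremophil-11-en-3-one
Product: 22 10βH-eremophil-11-ene-3α,8β,9β-triol
Conditions: Li, NH3(l), THF, EtOH, −78 to −33 °C; then NH4Cl
Reagents that add atoms: none
Why: Dissolving-metal reduction should give the thermodynamically favoured equatorial 3α-alcohol (hydride reagents would be pushed to the equatorial trajectory by the syn-axial C5 methyl) and cleaves the benzyl ether in the same operation, the isolated alkene being inert.

Step 12
Reactants: 22 10βH-eremophil-11-ene-3α,8β,9β-triol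
Product: 23 8β,9β-(isopropylidenedioxy)-10βH-eremophil-11-en-3α-ol
Conditions: 2,2-dimethoxypropane, PPTS (cat.), CH2Cl2, rt
Reagents that add atoms: 2,2-dimethoxypropane, COC(C)(C)OC
Why: Acetonide formation is selective for the cis-8,9-diol (five-membered dioxolane) and leaves the isolated equatorial 3-hydroxyl free.

Step 13
Reactants: 23 8β,9β-(isopropylidenedioxy)-10βH-eremophil-11-en-3α-ol; 8 (R)-5-[(Z)-2-methylbut-2-enoyloxy]hex-2-ynoic acid
Product: 24 8β,9β-(isopropylidenedioxy)-10βH-eremophil-11-en-3α-yl (R)-5-[(Z)-2-methylbut-2-enoyloxy]hex-2-ynoate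
Conditions: DCC, DMAP (5 mol%), CH2Cl2, −20 to 0 °C
Reagents that add atoms: none
Why: Steglich esterification of the single free secondary alcohol proceeds with retention at C3, and using the alkynoic acid avoids exposing a (Z)-enoate to the acylation conditions.

Step 14
Reactants: 24 8β,9β-(isopropylidenedioxy)-10βH-eremophil-11-en-3α-yl (R)-5-[(Z)-2-methylbut-2-enoyloxy]hex-2-ynoate
Product: 25 8β,9β-(isopropylidenedioxy)-10βH-eremophil-11-en-3α-yl (2Z,5R)-5-[(Z)-2-methylbut-2-enoyloxy]hex-2-enoate
Conditions: H2 (1 atm), Pd/CaCO3 poisoned with Pb(OAc)2 (Lindlar catalyst), quinoline, EtOAc, rt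
Reagents that add atoms: none
Why: Lindlar semi-hydrogenation adds H2 syn to the alkyne on the poisoned palladium surface, giving the (Z)-enoate while the isopropenyl and angelate alkenes should stay untouched.

Step 15
Reactants: 25 8β,9β-(isopropylidenedioxy)-10βH-eremophil-11-en-3α-yl (2Z,5R)-5-[(Z)-2-methylbut-2-enoyloxy]hex-2-enoate
Product: 26 8β,9β-dihydroxy-10βH-eremophil-11-en-3α-yl (2Z,5R)-5-[(Z)-2-methylbut-2-enoyloxy]hex-2-enoate (CNP0395983.1)
Conditions: AcOH/H2O 4:1, 40 °C
Reagents that add atoms: none
Why: Mild aqueous acid hydrolyses the isopropylidene acetal without cleaving the two esters or isomerising the (Z)-alkenes.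

Compound list
1 | 3,3-diethoxyprop-1-ene (acrolein diethyl acetal) | C=CC(OCC)OCC | starting material
2 | 3,3-bis(benzyloxy)prop-1-ene | C=CC(OCc1ccccc1)OCc1ccccc1 | intermediate
3 | 2,2-bis(benzyloxy)acetaldehyde | O=CC(OCc1ccccc1)OCc1ccccc1 | intermediate
4 | (R)-pent-4-yn-2-ol | C#CC[C@@H](C)O | starting material
5 | angelic acid, (Z)-2-methylbut-2-enoic acid | OC(=O)/C(C)=C\C | starting material
6 | (Z)-2-methylbut-2-enoic 2,4,6-trichlorobenzoic anhydride (not isolated) | O=C(OC(=O)/C(C)=C\C)c1c(Cl)cc(Cl)cc1Cl | intermediate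
7 | (R)-pent-4-yn-2-yl (Z)-2-methylbut-2-enoate | C#CC[C@@H](C)OC(=O)/C(C)=C\C | intermediate
8 | (R)-5-[(Z)-2-methylbut-2-enoyloxy]hex-2-ynoic acid | OC(=O)C#CC[C@@H](C)OC(=O)/C(C)=C\C | intermediate
9 | 2-methylbut-1-en-3-yne | C=C(C)C#C | starting material
10 | 3-methylcyclohex-2-en-1-one | CC1=CC(=O)CCC1 | starting material
11 | [(E)-3-methylbuta-1,3-dienyl]bis(2-methylpropyl)alane (not isolated) | C=C(C)/C=C/[Al](CC(C)C)CC(C)C | intermediate
12 | diisobutylaluminium enolate (C3=C4) of 3-methyl-3-[(E)-3-methylbuta-1,3-dienyl]cyclohexanone, C5 as in 13 (not isolated) | C=C(C)/C=C/[C@@]1(C)CCCC(O[Al](CC(C)C)CC(C)C)=C1 | intermediate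
13 | (2R,3R)-2,3-dimethyl-3-[(E)-3-methylbuta-1,3-dienyl]cyclohexanone | C=C(C)/C=C/[C@@]1(C)CCCC(=O)[C@@H]1C | intermediate
14 | trimethylsilyl enol ether (C3=C2) of 13 (not isolated) | C=C(C)/C=C/[C@@]1(C)CCC=C(O[Si](C)(C)C)[C@@H]1C | intermediate
15 | (5R,6R)-5,6-dimethyl-5-[(E)-3-methylbuta-1,3-dienyl]cyclohex-2-en-1-one | C=C(C)/C=C/[C@@]1(C)CC=CC(=O)[C@@H]1C | intermediate
16 | (5R,6R)-1-(tert-butyldimethylsilyloxy)-5,6-dimethyl-5-[(E)-3-methylbuta-1,3-dienyl]cyclohexa-1,3-diene | C=C(C)/C=C/[C@@]1(C)C=CC=C(O[Si](C)(C)C(C)(C)C)[C@@H]1C | intermediate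
17 | 2-[(2Z)-4-{(1S,6R)-5-(tert-butyldimethylsilyloxy)-1,6-dimethylcyclohexa-2,4-dien-1-yl}-2-methylbut-2-en-1-yl]-4,4,5,5-tetramethyl-1,3,2-dioxaborolane | CC1(C)OB(C/C(C)=C\C[C@@]2(C)C=CC=C(O[Si](C)(C)C(C)(C)C)[C@@H]2C)OC1(C)C | intermediate
18 | pinacol borate of the (7R,8S)-homoallylic alcohol: ring A silyl dienol ether carrying on C5 the chain CH2–CH(isopropenyl)–CH(OBpin)–CH(OBn)2 (not isolated) | C=C(C)[C@H]([C@H](OB1OC(C)(C)C(C)(C)O1)C(OCc1ccccc1)OCc1ccccc1)C[C@@]2(C)C=CC=C(O[Si](C)(C)C(C)(C)C)[C@@H]2C | intermediate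
19 | 8-O-(pinacolboryl) ether of 20 (not isolated) | C=C(C)[C@H]1C[C@@]2(C)[C@H](C=CC(=O)[C@@H]2C)[C@@H](OCc3ccccc3)[C@H]1OB4OC(C)(C)C(C)(C)O4 | intermediate
20 | 9β-(benzyloxy)-8β-hydroxy-10βH-eremophila-1,11-dien-3-one (4β,5β-dimethyl, 7β-isopropenyl) | C=C(C)[C@H]1C[C@@]2(C)[C@H](C=CC(=O)[C@@H]2C)[C@@H](OCc3ccccc3)[C@H]1O | intermediate
21 | 9β-(benzyloxy)-8β-hydroxy-10βH-eremophil-11-en-3-one | C=C(C)[C@H]1C[C@@]2(C)[C@H](CCC(=O)[C@@H]2C)[C@@H](OCc3ccccc3)[C@H]1O | intermediate
22 | 10βH-eremophil-11-ene-3α,8β,9β-triol | C=C(C)[C@H]1C[C@@]2(C)[C@H](CC[C@@H](O)[C@@H]2C)[C@@H](O)[C@H]1O | intermediate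
23 | 8β,9β-(isopropylidenedioxy)-10βH-eremophil-11-en-3α-ol | C=C(C)[C@H]1C[C@@]2(C)[C@H](CC[C@@H](O)[C@@H]2C)[C@@H](OC3(C)C)[C@H]1O3 | intermediate
24 | 8β,9β-(isopropylidenedioxy)-10βH-eremophil-11-en-3α-yl (R)-5-[(Z)-2-methylbut-2-enoyloxy]hex-2-ynoate | C=C(C)[C@H]1C[C@@]2(C)[C@H](CC[C@@H](OC(=O)C#CC[C@@H](C)OC(=O)/C(C)=C\C)[C@@H]2C)[C@@H](OC3(C)C)[C@H]1O3 | intermediate
25 | 8β,9β-(isopropylidenedioxy)-10βH-eremophil-11-en-3α-yl (2Z,5R)-5-[(Z)-2-methylbut-2-enoyloxy]hex-2-enoate | C=C(C)[C@H]1C[C@@]2(C)[C@H](CC[C@@H](OC(=O)/C=C\C[C@@H](C)OC(=O)/C(C)=C\C)[C@@H]2C)[C@@H](OC3(C)C)[C@H]1O3 | intermediate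
26 | 8β,9β-dihydroxy-10βH-eremophil-11-en-3α-yl (2Z,5R)-5-[(Z)-2-methylbut-2-enoyloxy]hex-2-enoate (CNP0395983.1) | C=C(C)[C@H]1C[C@@]2(C)[C@H](CC[C@@H](OC(=O)/C=C\C[C@@H](C)OC(=O)/C(C)=C\C)[C@@H]2C)[C@@H](O)[C@H]1O | target

Total step count: 15. Longest linear sequence: 11 steps (steps 5 to 15); aldehyde 3 and acid 8 are each made in 2 steps.

Steps most likely to fail

Step 9. What may go wrong: protodesilylation of the silyl dienol ether by the phosphoric acid (or by adventitious triflic acid) before ring closure, so that C10 is no longer nucleophilic when the oxocarbenium ion is generated. Fallback: the two bond formations are separated and the nucleophile is generated only in the presence of the electrophile. Setting out from 17, the catalysed allylboration with 3 is run as above and worked up with dilute aqueous HCl, which hydrolyses both the borate 18 and the dienol ether and gives the enone alcohol F1. F1 is then treated with TMSOTf and i-Pr2NEt (CH2Cl2, −78 to −20 °C): O8 is silylated and the enone is soft-enolised to the bis(trimethylsilyl) dienol ether F2, the acetal is ionised and ring B closes to the 8-O-trimethylsilyl ether F3, and acidic work-up brings the route back at 20.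

Step 8. What may go wrong: poor chemoselectivity of the nickel hydride between the side-chain diene and the cyclic siloxydiene, or reduction of the latter. Fallback: the order of events is changed so that the hydroboration is done while the side chain is the only diene. Setting out from 13, the same nickel-catalysed 1,4-hydroboration gives the allylboronate ketone F4. Dehydrogenation by the Mukaiyama method (LiN(i-Pr)2, then N-tert-butylbenzenesulfinimidoyl chloride, THF, −78 °C), chosen because it needs neither palladium nor an oxidant that attacks the allylboronate, gives the allylboronate enone F5, and silylation (TBSOTf, Et3N) brings the route back at 17.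

Step 5. What may go wrong: sluggish or unselective C-alkylation of the aluminium enolate (proton transfer, polyalkylation). Fallback: the C4 methyl group is introduced by α′-alkylation of the enone instead of enolate trapping. Setting out from 9 and 10, the conjugate addition is run as above through 11 and 12 and quenched with aqueous NH4Cl to give ketone F6. IBX (DMSO, 70 °C) dehydrogenates it to enone F7, only the C1–C2 side carrying a β-hydrogen. Kinetic deprotonation at C4 with LiN(i-Pr)2 and methylation with MeI bring the route back at 15, any C4 epimer being converged in step 10.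

Further compounds
F1 | step 9 | enone alcohol: (5R,6R)-5,6-dimethylcyclohex-2-en-1-one carrying on C5 the chain CH2–CH(isopropenyl)–CH(OH)–CH(OBn)2, (7R,8S) | C=C(C)[C@H]([C@H](O)C(OCc1ccccc1)OCc1ccccc1)C[C@@]2(C)CC=CC(=O)[C@@H]2C
F2 | step 9 | 8-O-trimethylsilyl ether and trimethylsilyl dienol ether of F1 (not isolated) | C=C(C)[C@H]([C@H](O[Si](C)(C)C)C(OCc1ccccc1)OCc1ccccc1)C[C@@]2(C)C=CC=C(O[Si](C)(C)C)[C@@H]2C
F3 | step 9 | 8-O-trimethylsilyl ether of 20 (not isolated) | C=C(C)[C@H]1C[C@@]2(C)[C@H](C=CC(=O)[C@@H]2C)[C@@H](OCc3ccccc3)[C@H]1O[Si](C)(C)C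
F4 | step 8 | allylboronate ketone: (2R,3R)-2,3-dimethyl-3-[(2Z)-3-methyl-4-(4,4,5,5-tetramethyl-1,3,2-dioxaborolan-2-yl)but-2-enyl]cyclohexanone | CC1(C)OB(C/C(C)=C\C[C@@]2(C)CCCC(=O)[C@@H]2C)OC1(C)C
F5 | step 8 | allylboronate enone: (5R,6R)-5,6-dimethyl-5-[(2Z)-3-methyl-4-(4,4,5,5-tetramethyl-1,3,2-dioxaborolan-2-yl)but-2-enyl]cyclohex-2-en-1-one | CC1(C)OB(C/C(C)=C\C[C@@]2(C)CC=CC(=O)[C@@H]2C)OC1(C)C
F6 | step 5 | (S)-3-methyl-3-[(E)-3-methylbuta-1,3-dienyl]cyclohexanone | C=C(C)/C=C/[C@@]1(C)CCCC(=O)C1
F7 | step 5 | (S)-5-methyl-5-[(E)-3-methylbuta-1,3-dienyl]cyclohex-2-en-1-one | C=C(C)/C=C/[C@@]1(C)CC=CC(=O)C1
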